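- You ask for a quick number for what the winter run reaches at 82 min, so I test first whether the free catalyst lasts long enough in that flask; the two orders come after.

| flask | substrate | coupling partner | free catalyst | time |
|---|---|---|---|---|
| dawn | 0.0800 M | 0.0960 M | 0.00800 M |  |
| spring | 0.0800 M | 0.190 M | 0.00800 M |  |
| summer | 0.0800 M | 0.0960 M | 0.00400 M |  |
| autumn | 0.120 M | 0.0960 M | 0.00800 M |  |
| winter | 0.200 M | 0.0960 M | 0.00800 M | 82 min |

| run | time / min | [product] / M |
|---|---|---|
| dawn run | 2.9 | 0.0226 |
| dawn run | 8.9 | 0.0361 |
| dawn run | 17 | 0.0402 |
| dawn run | 27 | 0.0421 |
| dawn run | 39 | 0.0454 |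
| dawn run | 52 | 0.0458 |
| dawn run | 66 | 0.0474 |
| dawn run | 82 | 0.0505 |
| spring run | 2.9 | 0.0199 |
| spring run | 8.9 | 0.0258 |
| spring run | 17 | 0.0294 |
| spring run | 27 | 0.0362 |
| spring run | 39 | 0.0428 |
| spring run | 52 | 0.0472 |
| spring run | 66 | 0.0518 |
| spring run | 82 | 0.0561 |
| summer run | 2.9 | 0.0131 |
| summer run | 8.9 | 0.0210 |
| summer run | 17 | 0.0251 |
| summer run | 27 | 0.0276 |
| summer run | 39 | 0.0315 |
| summer run | 52 | 0.0344 |
| summer run | 66 | 0.0379 |
| summer run | 82 | 0.0402 |
| autumn run | 2.9 | 0.0331 |
| autumn run | 8.9 | 0.0554 |
| autumn run | 17 | 0.0645 |
| autumn run | 27 | 0.0693 |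
| autumn run | 39 | 0.0728 |
| autumn run | 52 | 0.0743 |
| autumn run | 66 | 0.0740 |
| autumn run | 82 | 0.0771 |

(standard deviation of a reading: 6 × 10⁻⁴ M)

1. the power of [free catalyst] that the first rate follows, about the charge of the dawn run; measure it at two percent of substrate made into product
2. the power of [substrate] that the first rate follows, about the charge of the dawn run; measure it at two percent of substrate made into product (one fixed amount of product, the same in the runs compared)
3. product in the winter run at 82 min, as a share of the substrate charged

- Overall: substrate + coupling partner -> product, with free catalyst as catalyst.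
- Constant volume, constant temperature.
- A reading of a species includes what of it is bound.
- An order is taken over about fifteen percent of the charge, up and down.

- I read the dawn run at both ends. Its late slope is 1.53 × 10⁻⁴ M min⁻¹, and running that line back from 27 min leaves a burst of 0.0380 M.
- I take the burst to end when the coupling partner has killed the free catalyst, since the spring run, with more partner, stands lower at 17 min: 0.0294 M against 0.0402 M.
- If substrate and partner compete for free catalyst, each unit of catalyst delivers a fixed amount of product weighted by partner over substrate. I call this the catalyst allowance, a selectivity factor: the integral of (R/S) dP, divided by the catalyst charge.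
- With R and S the charges, that integral is P + (R − S)·ln(S/(S − P)). The dawn burst gives an allowance of 6.03.
- In the winter run, consuming the whole partner charge needs 0.0280 M of that integral, while the catalyst charge pays for 0.0483 M. So the partner, not catalyst death, is the limiting reagent, and I commit to 48.0 %.
- For the orders, the first readings give 0.787 in catalyst and 0.941 in substrate. Both are rough, because dawn has already turned 28.2 % by then.
- The forecast says 0.92, 0.97 and 47.5 %, on the ground that “the catalyst outlasts the partner”. Its orders stand above mine, and its yield just below.

    free catalyst + substrate → catalyst-substrate complex (29.52 M⁻¹ min⁻¹)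
    catalyst-substrate complex + coupling partner → product + free catalyst (76.20 M⁻¹ min⁻¹)
    substrate + coupling partner → product (0.07860 M⁻¹ min⁻¹)
    free catalyst + coupling partner → spent catalyst + coupling partner (4.986 M⁻¹ min⁻¹)

- The winter run gives 48.0 %, with orders 0.78 in catalyst and 0.71 in substrate. Removing the partner's killing of free catalyst leaves that yield unchanged. In the spring run, an allowance of 6.03 pays for 0.0483 M, while reaching a quarter of the substrate asks 0.0516 M, which puts the end of the burst near that point. The spring run reaches a quarter at 3.37 min and half at 34.1 min.

All runs are calculated on assumed constants; the scatter is artificial.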